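**Retrosynthetic overview**
1. Obtusane ⇐ C2–Cl/C3–Br from the C2=C3 alkene of an 8-bromo-β-chamigrene (8): epoxide → trans-bromohydrin → bromine-assisted, retentive OH→Cl.
2. C8–Br ⇐ C8–OH by SN2 inversion; C11=CH2 ⇐ C11 ketone.
3. Ring B and spiro C6 ⇐ Diels–Alder of isoprene with (S)-4-hydroxy-3,3-dimethyl-2-methylidenecyclohexanone (key step; ring A is bought, ring B is formed second).
4. Dienophile ⇐ (S)-3-hydroxy-2,2-dimethylcyclohexanone by methylenation, SeO2 allylic oxidation and MnO2 oxidation.

Assumption: (S)-3-hydroxy-2,2-dimethylcyclohexan-1-one is bought as the enantiopure commercial compound.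
Spiro compounds use the target's numbering: C1–C5 ring B, C6 spiro, C7 (CMe2) to C11 (C=CH2) ring A. The stereochemical arguments below are conformational reasoning, not experimental results.

**Step 1**
Reactants: 1, (S)-3-hydroxy-2,2-dimethylcyclohexan-1-one
Product: 2, (S)-2,2-dimethyl-3-methylidenecyclohexan-1-ol
Conditions: Zn, CH2Br2, TiCl4 (pre-formed, 3 equiv), THF–CH2Cl2, 0 °C → rt
Reagents that add atoms: dibromomethane, BrCBr
Why: Takai–Lombardo methylenation is non-basic, so the hindered ketone is olefinated without retro-aldol opening of the α-quaternary β-hydroxy ketone, and the free OH is tolerated; the carbinol centre is untouched.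

**Step 2**
Reactants: 2
Product: 3, (1S,4RS)-2,2-dimethyl-3-methylidenecyclohexane-1,4-diol (C4 epimers, both used)
Conditions: SeO2 (0.5 equiv), t-BuOOH, CH2Cl2, rt
Reagents that add atoms: selenium dioxide, O=[Se]=O; tert-butyl hydroperoxide (terminal oxidant), CC(C)(C)OO
Why: Riley allylic oxidation (ene reaction then [2,3]-sigmatropic shift) hydroxylates the only allylic CH2 and keeps the alkene exocyclic, as in β-pinene → pinocarveol.

**Step 3**
Reactants: 3
Product: 4, (S)-4-hydroxy-3,3-dimethyl-2-methylidenecyclohexan-1-one
Conditions: activated MnO2 (excess), CH2Cl2, rt; used at once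
Reagents that add atoms: none
Why: MnO2 oxidises only the allylic alcohol, so both C4 epimers converge on the enone and the saturated neopentyl carbinol is left alone.

**Step 4 (key step)**
Reactants: 4; 5, isoprene (10 equiv)
Product: 6, (6R,8S)-8-hydroxy-3,7,7-trimethylspiro[5.5]undec-2-en-11-one
Conditions: Me2AlCl (2.2 equiv), CH2Cl2, −78 → −20 °C; chromatography
Reagents that add atoms: none (isoprene is reactant 5)
Why: Lewis-acid-promoted Diels–Alder gives the "para" adduct (methyl 1,4 to the spiro carbon); with the O–Al substituent equatorial, the gem-dimethyl methyl on its face is axial, so isoprene bonds to the exocyclic carbon from the opposite face, setting C6 with C1 trans to O8.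

**Step 5**
Reactants: 6
Product: 7, (6S,8S)-3,7,7-trimethyl-11-methylidenespiro[5.5]undec-2-en-8-ol
Conditions: Ph3PCH3Br, KOt-Bu (4 equiv), PhMe, 90 °C
Reagents that add atoms: methyltriphenylphosphonium bromide, C[P+](c1ccccc1)(c1ccccc1)c1ccccc1.[Br-]
Why: Wittig methylenation under forcing, salt-free conditions converts the hindered non-epimerisable ketone; the remote hydroxyl is carried as its alkoxide.

**Step 6**
Reactants: 7
Product: 8, (6S,8R)-8-bromo-3,7,7-trimethyl-11-methylidenespiro[5.5]undec-2-ene
Conditions: PPh3, CBr4, 2,6-lutidine, PhMe, 70 °C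
Reagents that add atoms: carbon tetrabromide, BrC(Br)(Br)Br
Why: Appel reaction displaces the alkoxyphosphonium by bromide with SN2 inversion, turning the (8S) carbinol into the (8R) equatorial bromide cis to C1.

**Step 7**
Reactants: 8
Product: 9, (2S,3R,6S,8R)-8-bromo-2,3-epoxy-3,7,7-trimethyl-11-methylidenespiro[5.5]undecane (epoxide oxygen cis to C7)
Conditions: m-CPBA (1.05 equiv), NaHCO3, CH2Cl2, −20 °C
Reagents that add atoms: m-CPBA, OOC(=O)c1cccc(Cl)c1
Why: Prilezhaev epoxidation picks the trisubstituted alkene over the hindered 1,1-disubstituted one; C11 is pseudo-axial on ring B and its methylidene lies under C1/C2, so the peracid attacks the face syn to C7.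

**Step 8**
Reactants: 9
Product: 10, (2S,3S,6S,8R)-3,8-dibromo-3,7,7-trimethyl-11-methylidenespiro[5.5]undecan-2-ol
Conditions: 48% aq. HBr (1.2 equiv), Et2O, −20 °C, short reaction time
Reagents that add atoms: hydrogen bromide, Br
Why: Acid-mediated epoxide opening is Markovnikov and anti, so bromide enters at tertiary C3 with inversion (as 1-methylcyclohexene oxide gives trans-2-bromo-2-methylcyclohexanol); attack at C2 is electronically disfavoured and blocked by the methylidene.

**Step 9**
Reactants: 10
Product: 11, obtusane, (2S,3S,6S,8R)-3,8-dibromo-2-chloro-3,7,7-trimethyl-11-methylidenespiro[5.5]undecane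
Conditions: PPh3, NCS (pre-mixed), CH2Cl2, 0 °C → rt (40 °C if needed)
Reagents that add atoms: N-chlorosuccinimide, O=C1CCC(=O)N1Cl
Why: Appel-type deoxychlorination with neighbouring-group participation: direct SN2 at C2 is neopentyl-like and blocked, so the C3 bromine assists ionisation to a bromonium and chloride opens it at C2 from the original C–O face (net retention); the regioisomeric tertiary chloride would have an axial C2–Br clashing with C11 and should revert through the same bromonium to the all-equatorial product.

**Compound list**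
1 | (S)-3-hydroxy-2,2-dimethylcyclohexan-1-one | O=C1CCC[C@H](O)C1(C)C | starting material
2 | (S)-2,2-dimethyl-3-methylidenecyclohexan-1-ol | C=C1CCC[C@H](O)C1(C)C | intermediate
3 | (1S,4RS)-2,2-dimethyl-3-methylidenecyclohexane-1,4-diol | C=C1C(O)CC[C@H](O)C1(C)C | intermediate
4 | (S)-4-hydroxy-3,3-dimethyl-2-methylidenecyclohexan-1-one | C=C1C(=O)CC[C@H](O)C1(C)C | intermediate
5 | isoprene (2-methylbuta-1,3-diene) | C=CC(C)=C | starting material
6 | (6R,8S)-8-hydroxy-3,7,7-trimethylspiro[5.5]undec-2-en-11-one | O=C1CC[C@H](O)C(C)(C)[C@]12CCC(C)=CC2 | intermediate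
7 | (6S,8S)-3,7,7-trimethyl-11-methylidenespiro[5.5]undec-2-en-8-ol | C=C1CC[C@H](O)C(C)(C)[C@]12CCC(C)=CC2 | intermediate
8 | (6S,8R)-8-bromo-3,7,7-trimethyl-11-methylidenespiro[5.5]undec-2-ene | C=C1CC[C@@H](Br)C(C)(C)[C@]12CCC(C)=CC2 | intermediate
9 | (2S,3R,6S,8R)-8-bromo-2,3-epoxy-3,7,7-trimethyl-11-methylidenespiro[5.5]undecane | C=C1CC[C@@H](Br)C(C)(C)[C@]12CC[C@@](C)(O3)[C@@H]3C2 | intermediate
10 | (2S,3S,6S,8R)-3,8-dibromo-3,7,7-trimethyl-11-methylidenespiro[5.5]undecan-2-ol | C=C1CC[C@@H](Br)C(C)(C)[C@]12CC[C@](C)(Br)[C@@H](O)C2 | intermediate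
11 | obtusane | C=C1CC[C@@H](Br)C(C)(C)[C@]12CC[C@](C)(Br)[C@@H](Cl)C2 | target

**Totals**
Total steps: 9. Longest linear sequence: 9 (from 1; isoprene is bought).

**Three steps most likely to fail**
1. Step 9 (retentive chlorination; elimination or the wrong Br/Cl regioisomer may compete). Fallback: reverse the halogen polarity — make the chlorohydrin from 8 with an electrophilic chlorine source in aqueous acetone (Cl to C2 on the open face, OH at C3), then brominate the tertiary alcohol by SN1 (TMSBr) and separate or recycle the C3 epimers.
2. Step 6 (SN2 at a neopentyl secondary carbinol; elimination or methyl shift may compete). Fallback: radical deoxybromination — convert the C8 alcohol to a xanthate or oxalate and trap the C8 radical with BrCCl3, so the configuration is set by the ring and the epimers are separated.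
3. Step 4 (facial and regioselectivity with a hindered dienophile carrying a free OH). Fallback: change the controlling group — run the cycloaddition on the O-TIPS ether of 4 so that a bulky equatorial silyloxy group fixes the half-chair, and desilylate before step 6 (two extra steps).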